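**Retrosynthetic overview**
1. Macrocarpal H ⇒ Wittig methylenation of the C4 ketone 11. The exocyclic alkene is installed last because it would not survive hydrogenation.
2. C1 (β, equatorial) ⇒ α-face hydrogenation of the Δ1(2) olefin 10. The 10β-methyl blocks the β face. 10 comes from deconjugation of enone 9.
3. The C1–CH(iBu)Ar bond ⇒ a bioinspired vinylogous (dienamine) addition of enone 6 to the o-quinone methide formed from 2,4,6-trihydroxyisophthalaldehyde and isovaleraldehyde.
4. Enone 6 ⇐ Saegusa desaturation of the C4 ketone 3 ⇐ ozonolysis of β-eudesmol. β-Eudesmol supplies both decalin rings and C5, C7, C10, C11 with the natural configuration. The C4 ketone makes C1 the γ-position of an enone.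

No ring is formed in the route; the aryl ring is attached by C–C bond formation in step 4.

Assumptions:
- Natural (+)-β-eudesmol and 2,4,6-trihydroxyisophthalaldehyde are purchasable.
- The vinylogous o-QM addition in step 4 gives the benzylic (S) centre with useful diastereoselectivity. The minor diastereomer is removed by HPLC.

---

**Step 1**
Reactants: 1 (β-eudesmol); 2 (ozone)
Product: 3 (4-oxo-15-nor-eudesmane, β-eudesmol ozonolysis ketone)
Conditions: O3, CH2Cl2/MeOH, –78 °C; then Me2S, –78 °C → rt
Reagents that add atoms: ozone, O=[O+][O-] (supplies the ketone O; CH2O is lost)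
Why: Ozonolysis (oxidative alkene cleavage) converts the exocyclic methylene selectively to the C4 ketone. The tertiary alcohol is untouched. The trans-decalin is thermodynamically stable, so C5, C7 and C10 are preserved.

**Step 2**
Reactants: 3; 4 (chlorotrimethylsilane)
Product: 5 (C3=C4 TMS enol ether, with the tertiary alcohol as its TMS ether)
Conditions: LDA (2.3 equiv), THF, –78 °C; then TMSCl, Et3N, –78 °C → rt
Reagents that add atoms: chlorotrimethylsilane, C[Si](C)(C)Cl (two TMS groups)
Why: Kinetic deprotonation (silyl enol ether formation) occurs at the less hindered C3–H2 rather than the tertiary C5–H. The alkoxide is silylated at the same time.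

**Step 3**
Reactants: 5
Product: 6 (Δ2-4-one enone with free 11-OH)
Conditions: Pd(OAc)2 (10 mol%), p-benzoquinone, MeCN, rt; then 1 M HCl, THF
Reagents that add atoms: none (the TMS groups are removed on workup)
Why: Saegusa–Ito oxidation (Pd(II) enolate, β-hydride elimination) puts the C2=C3 bond in conjugation with C4=O. C1 is now the γ-position, which is what allows functionalization next to the quaternary C10.

**Step 4**
Reactants: 6; 7 (isovaleraldehyde); 8 (2,4,6-trihydroxyisophthalaldehyde)
Product: 9 (C1 α-substituted Δ2-4-one, Cβ = S)
Conditions: benzylamine (20 mol%), AcOH (40 mol%), toluene, 4 Å MS, 60 °C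
Reagents that add atoms: none beyond the listed reactants (H2O is lost)
Why: Knoevenagel-type condensation of 7 with 8 gives the o-quinone methide (o-QM). The amine converts 6 into a linear dienamine. The γ-carbon C1 then adds 1,4 to the o-QM (vinylogous Michael addition). Attack occurs anti to the 10β-methyl, which sets C1 as α, and the open transition state sets the benzylic centre. Only one ring carbon of 8 is free, so mono-alkylation is enforced.

**Step 5**
Reactants: 9
Product: 10 (β,γ-enone, Δ1(2), C4=O)
Conditions: KOt-Bu (6 equiv), THF, 0 °C; then AcOH, –78 °C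
Reagents that add atoms: none (AcOH supplies only H)
Why: γ-Deprotonation gives the extended dienolate. Kinetic α-protonation at C3 deconjugates it to the β,γ-enone. This converts the wrongly configured C1 into an sp2 centre and leaves the benzylic stereocentre untouched.

**Step 6**
Reactants: 10
Product: 11 (saturated ketone, 1β side chain)
Conditions: H2 (1 atm), 10% Pd/C, EtOAc, rt
Reagents that add atoms: none (H2 only)
Why: Heterogeneous hydrogenation of the trisubstituted olefin occurs from the α face, away from the axial 10β-methyl. H is delivered to C1α, so the side chain ends up β and equatorial. The C4 ketone and the H-bonded aryl aldehydes survive.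

**Step 7**
Reactants: 11; 12 (methylenetriphenylphosphorane)
Product: 13 (macrocarpal H)
Conditions: Ph3P+CH3 Br– (8 equiv), KOt-Bu (10 equiv), THF, 0 → 50 °C; then pH 4 workup
Reagents that add atoms: Ph3P=CH2, C=P(c1ccccc1)(c1ccccc1)c1ccccc1 (leaves the =CH2)
Why: Wittig methylenation installs the 4(15)-exocyclic alkene. The two aryl aldehydes are deactivated as chelated phenolates and should not compete. The trans-decalin prevents C5 epimerisation.

---

**Compound list**
1 | β-eudesmol, 2-[(2R,4aR,8aS)-4a-methyl-8-methylidene-decahydronaphthalen-2-yl]propan-2-ol | C=C1CCC[C@]2(C)CC[C@@H](C(C)(C)O)C[C@@H]12 | starting material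
2 | ozone | O=[O+][O-] | starting material (reagent)
3 | (4aR,7R,8aR)-7-(2-hydroxypropan-2-yl)-4a-methyloctahydronaphthalen-1(2H)-one | O=C1CCC[C@]2(C)CC[C@@H](C(C)(C)O)C[C@@H]12 | intermediate
4 | chlorotrimethylsilane | C[Si](C)(C)Cl | starting material (reagent)
5 | bis-TMS derivative of 3 (TMS enol ether C3=C4, TMS ether on C11), same ring stereochemistry | C[Si](C)(C)OC1=CCC[C@]2(C)CC[C@@H](C(C)(C)O[Si](C)(C)C)C[C@@H]12 | intermediate
6 | (4aS,7R,8aR)-7-(2-hydroxypropan-2-yl)-4a-methyl-4,4a,5,6,7,8-hexahydronaphthalen-1(8aH)-one (Δ2-4-one) | O=C1C=CC[C@]2(C)CC[C@@H](C(C)(C)O)C[C@@H]12 | intermediate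
7 | isovaleraldehyde (3-methylbutanal) | CC(C)CC=O | starting material
8 | 2,4,6-trihydroxyisophthalaldehyde | O=Cc1c(O)c(C=O)c(O)cc1O | starting material
9 | 6 bearing a 1α-[(S)-1-(2,4,6-trihydroxy-3,5-diformylphenyl)-3-methylbutyl] group at C1 | O=C1C=C[C@H]([C@H](CC(C)C)c2c(O)c(C=O)c(O)c(C=O)c2O)[C@]2(C)CC[C@@H](C(C)(C)O)C[C@@H]12 | intermediate
10 | Δ1(2) β,γ-enone isomer of 9 (C1 sp2, C3H2, C4=O), same benzylic configuration | O=C1CC=C([C@H](CC(C)C)c2c(O)c(C=O)c(O)c(C=O)c2O)[C@]2(C)CC[C@@H](C(C)(C)O)C[C@@H]12 | intermediate
11 | 4-oxo-nor analogue of the target (1β side chain, 5α-H, 7β, 10β-Me) | O=C1CC[C@@H]([C@H](CC(C)C)c2c(O)c(C=O)c(O)c(C=O)c2O)[C@]2(C)CC[C@@H](C(C)(C)O)C[C@@H]12 | intermediate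
12 | methylenetriphenylphosphorane | C=P(c1ccccc1)(c1ccccc1)c1ccccc1 | starting material (reagent)
13 | macrocarpal H | C=C1CC[C@@H]([C@H](CC(C)C)c2c(O)c(C=O)c(O)c(C=O)c2O)[C@]2(C)CC[C@@H](C(C)(C)O)C[C@@H]12 | target

**Totals:** 7 steps in total; the longest linear sequence is 7 steps (all steps are linear from 1).

**Three steps most likely to fail**
1. **Step 4** (γ-selective vinylogous o-QM addition next to the quaternary C10, and diastereoselectivity at the benzylic carbon).
   Fallback: build the bond in two stages. Make the TBS dienol ether of 6 and do a Lewis-acid vinylogous Mukaiyama aldol with 7, which gives the γ-alkylidene trienone. Then add 8 by 1,6-Friedel–Crafts addition.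
2. **Step 5** (deconjugative protonation in a polyanionic medium, with possible α′-enolisation at C5).
   Fallback: skip deconjugation. Equilibrate C1 in 9 with DBU to the thermodynamic epimer, then do a conjugate reduction of C2=C3 (H2/Pd/C or Stryker's reagent) to fix C1 by thermodynamic control.
3. **Step 7** (Wittig on a ketone in the presence of the phenolic dialdehyde).
   Fallback: change the order. Use unformylated phloroglucinol in large excess in step 4 to favour mono-C-alkylation, run the same sequence through Wittig methylenation on the phenol, and introduce both CHO groups last by Vilsmeier–Haack formylation.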